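We start from a constant the runs so far can give: a rate constant for a step against partner, taken as the same for every step. The two earlier runs and the flask asked about are these:

| flask | substrate | partner | scavenger | remark | time |
|---|---|---|---|---|---|
| north-west | 38 mM | 1.8 equiv | 0.67 equiv | run made earlier |  |
| north | 38 mM | 1.8 equiv | 1.5 equiv | run made earlier |  |
| flask | 38 mM | 1.80 equiv | 1.00 equiv |  | 2.5 min |

| run | time / s | substrate / % | first product / % | double product / % |
|---|---|---|---|---|
| north-west | 15.0 | 86 | 12 | 0 |
| north-west | 40.0 | 70 | 23 | 4 |
| north-west | 80.0 | 55 | 32 | 9 |
| north-west | 120 | 43 | 34 | 15 |
| north | 30.0 | 77 | 17 | 2 |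
| north | 60.0 | 61 | 31 | 6 |
| north | 90.0 | 53 | 35 | 9 |
| north | 120 | 45 | 36 | 15 |

(scatter of a reading: 1.5 percentage points)

- a reading of substrate is of its free form alone

1. how much substrate there is at 2.5 min, in percent of the substrate charged
2. how much first product there is at 2.5 min, in percent of the substrate charged
3. how much double product there is at 2.5 min, in percent of the substrate charged
4. how much triple product there is at 2.5 min, in percent of the substrate charged

At 120 s the two runs read 43% and 45% of substrate, a gap of 2 percentage points against a scatter of 1.5 points, though scavenger differs between them. So we set scavenger aside and take their geometric mean, 44.0%.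

Let s be the steps taken per substrate charged. If the steps run equally fast, the fractions form a ladder (a Poisson distribution): substrate exp(−s), first product s times that, double product s squared over 2 times it, triple product s cubed over 6 times it. The mean gives s = 0.821. The ladder then puts first product at 36.1% and double product at 14.8%, against readings of 34% and 36%, then 15% and 15%, so we keep it.

Scaling s by time to 2.5 min gives 1.03 and 35.7% substrate. That link is weak: each step uses one partner, so by our count about 0.979 equiv of partner stands at the last readings, of 1.8 equiv charged.

Reforged, s = equiv of partner × (1 − exp(−k × substrate charged × t)). The readings then give the step constant k, 0.134 /M/s. For the flask s = 0.960, so we commit to 38.3% substrate, 36.8% first product, 17.6% double product and 5.65% triple product.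

The forecast gives 38%, 36%, 19.5% and 6%, taking “the second step about as fast as the first”. Its double product stands above ours.

The flask gives 38.3%, 36.5%, 17.3% and 5.53%, so the forecast holds on all four.

    partner + double product → triple product + released group (k = 0.130 /M/s)
    substrate + partner → first product + released group (k = 0.130 /M/s)
    partner + triple product → tetra adduct + released group (k = 0.120 /M/s)
    substrate + released group ⇌ idle adduct, settled at all times (K = 36.0 /M)
    partner + first product → double product + released group (k = 0.130 /M/s)
    scavenger + released group → scavenged by-product (k = 59.0 /M/s)

At 2.50 min partner in the flask stands at 48% of its charge, and our step count gave 46.7%. With 23 mM of substrate and the equivalents held, the neighbouring flask has k × substrate × t smaller, so s = 0.665. The ladder then gives 51.4% substrate, 34.2% first product, 11.4% double product and 2.52% triple product. That neighbouring flask gives 52.0%, 33.9%, 11.0% and 2.42%.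

The readings were computed with constants of no real substance.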